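Assumptions: atoms carry the natural-product numbering (furan C1–C4, chain C5–C15, lactone C16–C19). Under that numbering the target is (10S,15R,16S; 7E,11E). Compounds 2 and 3 are treated as catalogue items. If needed, 2 comes from hydrogenating 3-(3-furyl)acrylic acid, and 3 comes from D-mannitol diacetonide with NaIO4.

## Retrosynthetic overview
1. Three pieces are bought: (R)-glycidol 1 (C9–C11, carries C10), 3-(furan-3-yl)propanoic acid 2 (furan plus C5–C6), and (R)-glyceraldehyde acetonide 3 (C14–C16, carries C15).
2. The last bond is C13–C14, made by Ni-electroreductive allyl–alkyl coupling of a west/central allylic acetate with an east β-acetoxy bromide. No protecting groups are used on the west/central chain; the acetonide bought in 3 is the only one in the route.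
3. East fragment: one photochemical α-C–H alkylation/lactonisation makes C16–C17, the γ-lactone and the C16 stereocentre, with induction from C15.
4. West/central fragment: C11=C12 comes from a stabilised Wittig reaction, C6–C7 from Ni-electrocatalytic decarboxylative alkenylation, and C7=C8 from carboalumination.
5. Rings: the furan is bought, and the γ-lactone is the only ring formed (Step 9, early in the east fragment).

## Route

**Step 1**
Reactants: 1, (R)-glycidol
Product: 4, (2S)-pent-4-yne-1,2-diol
Conditions: LiC≡CH·ethylenediamine (2.5 equiv), DMSO/THF, 0 °C → rt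
Reagents that add atoms: lithium acetylide, [Li]C#C
Why: Acetylide opens the terminal epoxide carbon by SN2 (epoxide alkynylation), and because the C–O bond at the stereocentre is never broken and the Payne shift of glycidol alkoxide is degenerate and stereoretentive, C10 is carried over unchanged.

**Step 2**
Reactants: 4
Product: 5, (2S,4E)-5-iodo-4-methylpent-4-ene-1,2-diol
Conditions: AlMe3 (5 equiv), Cp2ZrCl2 (0.3 equiv), CH2Cl2, 0 °C → rt; then I2, THF, −30 °C
Reagents that add atoms: trimethylaluminium, C[Al](C)C; iodine, II
Why: Negishi Zr-catalysed syn-carboalumination puts CH3 on the internal carbon and Al on the terminal carbon (the alkoxides are tolerated with excess AlMe3), and stereoretentive iodinolysis gives only the E-iodide that fixes the C7=C8 geometry.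

**Step 3**
Reactants: 2, 3-(furan-3-yl)propanoic acid
Product: 6, 1,3-dioxoisoindolin-2-yl 3-(furan-3-yl)propanoate
Conditions: N-hydroxyphthalimide, DIC, DMAP (cat.), CH2Cl2, rt
Reagents that add atoms: N-hydroxyphthalimide, O=C1c2ccccc2C(=O)N1O
Why: Carbodiimide (Steglich-type) esterification turns the acid into a redox-active ester that accepts one electron and loses CO2.

**Step 4**
Reactants: 5; 6 (1.5 equiv)
Product: 7, (2S,4E)-7-(furan-3-yl)-4-methylhept-4-ene-1,2-diol
Conditions: NiCl2·6H2O (10 mol %), 2,2′-bipyridine (12 mol %), AgNO3 (0.3 equiv), DMF, undivided cell, (+)Mg | (−)RVC, constant current, rt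
Reagents that add atoms: none
Why: In this Ni-electrocatalytic decarboxylative alkenylation, reduced Ni fragments 6 to the 2-(3-furyl)ethyl radical, which is captured by the alkenyl–Ni species from 5 and reductively eliminated with retention of the E geometry, while the free OH groups, the furan and C10 are untouched.

**Step 5**
Reactants: 7
Product: 8, ethyl (2E,4S,6E)-9-(furan-3-yl)-4-hydroxy-2,6-dimethylnona-2,6-dienoate
Conditions: TEMPO (10 mol %), PhI(OAc)2 (1.1 equiv), CH2Cl2, 0 °C; then Ph3P=C(CH3)CO2Et (2.5 equiv), rt, one pot
Reagents that add atoms: ethyl 2-(triphenylphosphoranylidene)propanoate, CCOC(=O)C(C)=P(c1ccccc1)(c1ccccc1)c1ccccc1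
Why: Oxoammonium oxidation is selective for the primary OH, and the α-hydroxy aldehyde is trapped in situ by the stabilised Wittig ylide to give the E-trisubstituted enoate (>95:5) under near-neutral conditions, so C10 does not epimerise.

**Step 6**
Reactants: 8
Product: 9, (2E,4S,6E)-9-(furan-3-yl)-2,6-dimethylnona-2,6-diene-1,4-diol
Conditions: DIBAL-H (3.5 equiv), CH2Cl2, −78 °C
Reagents that add atoms: none
Why: DIBAL-H reduces the enoate 1,2 to the allylic alcohol without touching the alkenes, the furan or C10.

**Step 7**
Reactants: 9
Product: 10, (2E,4S,6E)-9-(furan-3-yl)-4-hydroxy-2,6-dimethylnona-2,6-dien-1-yl acetate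
Conditions: AcCl (1.05 equiv), 2,4,6-collidine, CH2Cl2, −78 °C
Reagents that add atoms: acetyl chloride, CC(=O)Cl
Why: Sterically controlled mono-acylation takes the primary allylic OH over the secondary one, and acetate is chosen as the leaving group so that no nucleophilic alkoxide is released in Step 11.

**Step 8**
Reactants: 3, (R)-2,2-dimethyl-1,3-dioxolane-4-carbaldehyde
Product: 11, 1-[(4R)-2,2-dimethyl-1,3-dioxolan-4-yl]ethan-1-ol (both carbinol epimers)
Conditions: MeMgBr, THF, −78 °C → 0 °C
Reagents that add atoms: methylmagnesium bromide, C[Mg]Br
Why: This is a Grignard addition, and the new carbinol centre is deliberately left as a mixture because it becomes planar in Step 9, while C15 is untouched.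

**Step 9**
Reactants: 11 (1.5 equiv)
Product: 12, (5S)-5-[(1R)-1,2-dihydroxyethyl]-5-methyloxolan-2-one
Conditions: methyl acrylate (1.0 equiv), Ir[dF(CF3)ppy]2(dtbbpy)PF6 (1 mol %), quinuclidine (10 mol %), Bu4N·H2PO4 (25 mol %), MeCN, 450 nm LEDs, rt; then 2 M HCl, THF, 45 °C. The minor C16 epimer is removed by chromatography here or at 13.
Reagents that add atoms: methyl acrylate, C=CC(=O)OC
Why: Proposed new method: excited Ir(III) oxidises quinuclidine, and its radical cation abstracts the carbinol C–H, which is selectively activated by the O–H···phosphate hydrogen bond, so both epimers of 11 converge on one planar α-hydroxy radical; with no metal available for chelation and the OH engaged by phosphate, this radical should adopt the Cornforth/Felkin–Anh geometry (C16–O anti to C15–O), in which the dioxolane CH2/CMe2 blocks one face and acrylate adds from the H15 side to form C16–C17 with (16S); Ir(II) then reduces the α-ester radical, and the acid step closes the γ-lactone and removes the acetonide; the closest known reactions are the photoredox/HAT/hydrogen-bond α-C–H alkylation of simple achiral alcohols with acrylates to γ-lactones and the anti-selective polar additions to glyceraldehyde acetonide, whereas stereoconvergent 1,2-induction to a fully substituted carbinol on a glycerol-type substrate has not been shown.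

**Step 10**
Reactants: 12
Product: 13, (1S)-2-bromo-1-[(2S)-2-methyl-5-oxooxolan-2-yl]ethyl acetate. The spatial arrangement at C15 is unchanged; the descriptor changes only because CH2Br outranks C16.
Conditions: MeC(OMe)3, PPTS (cat.), CH2Cl2, rt; evaporate; AcBr, CH2Cl2, 0 °C → rt
Reagents that add atoms: trimethyl orthoacetate, CC(OC)(OC)OC (supplies CH3C of the acetate); acetyl bromide, CC(=O)Br (supplies Br)
Why: The cyclic orthoacetate is converted into the acetoxonium ion, which bromide opens at the unhindered primary carbon (acetoxy-bromide synthesis from 1,2-diols), so the C15–O bond is never broken and the C15 acetate and the C14 radical handle are installed together.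

**Step 11**
Reactants: 10; 13 (1.5 equiv)
Product: 14, 15-acetylirciformonin B, (1R,4E,6S,8E)-11-(furan-3-yl)-6-hydroxy-4,8-dimethyl-1-[(2S)-2-methyl-5-oxooxolan-2-yl]undeca-4,8-dien-1-yl acetate
Conditions: NiBr2·diglyme (10 mol %), 4,4′-di-tert-butyl-2,2′-bipyridine (12 mol %), NaI (1 equiv), Bu4NBF4, DMA, undivided cell, (+)Fe | (−)Ni foam, constant current (about 3 F/mol), rt
Reagents that add atoms: none
Why: Proposed new method: cathodically generated Ni(0) ionises the primary allylic acetate of 10 to the syn-π-allyl-Ni(II), and Ni(I) abstracts halogen from 13 (as the iodide formed in situ) to give the primary β-acetoxyalkyl radical, which, unlike the corresponding organozinc or organomagnesium, does not expel acetate; radical capture gives allyl(alkyl)Ni(III), which reductively eliminates at the unhindered CH2 terminus (C13) faster than syn/anti isomerisation, so the E-C11=C12 alkene, the free C10-OH, the lactone, the acetate and all three stereocentres are preserved; the closest known reactions are the Ni-catalysed Zn/Mn-mediated reductive allylation of alkyl halides with allylic esters and the Ni/photoredox single-electron Tsuji–Trost coupling, whereas the electroreductive version with a γ-hydroxy allylic acetate and a β-acyloxy halide has not been shown.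

## Compound list
1 | (R)-glycidol | OC[C@@H]1CO1 | starting material
2 | 3-(furan-3-yl)propanoic acid | OC(=O)CCc1ccoc1 | starting material
3 | (R)-2,2-dimethyl-1,3-dioxolane-4-carbaldehyde | CC1(C)O[C@H](CO1)C=O | starting material
4 | (2S)-pent-4-yne-1,2-diol | OC[C@@H](O)CC#C | intermediate
5 | (2S,4E)-5-iodo-4-methylpent-4-ene-1,2-diol | OC[C@@H](O)C/C(C)=C/I | intermediate
6 | 1,3-dioxoisoindolin-2-yl 3-(furan-3-yl)propanoate | O=C(CCc1ccoc1)ON1C(=O)c2ccccc2C1=O | intermediate
7 | (2S,4E)-7-(furan-3-yl)-4-methylhept-4-ene-1,2-diol | OC[C@@H](O)C/C(C)=C/CCc1ccoc1 | intermediate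
8 | ethyl (2E,4S,6E)-9-(furan-3-yl)-4-hydroxy-2,6-dimethylnona-2,6-dienoate | CCOC(=O)/C(C)=C/[C@@H](O)C/C(C)=C/CCc1ccoc1 | intermediate
9 | (2E,4S,6E)-9-(furan-3-yl)-2,6-dimethylnona-2,6-diene-1,4-diol | OC/C(C)=C/[C@@H](O)C/C(C)=C/CCc1ccoc1 | intermediate
10 | (2E,4S,6E)-9-(furan-3-yl)-4-hydroxy-2,6-dimethylnona-2,6-dien-1-yl acetate | CC(=O)OC/C(C)=C/[C@@H](O)C/C(C)=C/CCc1ccoc1 | intermediate
11 | 1-[(4R)-2,2-dimethyl-1,3-dioxolan-4-yl]ethan-1-ol (carbinol epimers) | CC1(C)O[C@H](CO1)C(C)O | intermediate
12 | (5S)-5-[(1R)-1,2-dihydroxyethyl]-5-methyloxolan-2-one | O[C@H](CO)[C@]1(C)CCC(=O)O1 | intermediate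
13 | (1S)-2-bromo-1-[(2S)-2-methyl-5-oxooxolan-2-yl]ethyl acetate | CC(=O)O[C@H](CBr)[C@]1(C)CCC(=O)O1 | intermediate
14 | 15-acetylirciformonin B | CC(=O)O[C@H](CC/C(C)=C/[C@@H](O)C/C(C)=C/CCc1ccoc1)[C@]1(C)CCC(=O)O1 | target

## Summary
Total steps: 11.
Longest linear sequence: 7 (Steps 1, 2, 4, 5, 6, 7, 11).

Steps most likely to fail:
1. **Step 9 (proposed new step).**
   - Risks: modest facial selectivity at C16, competing HAT at dioxolane C–H bonds, or loss of the β-C–O bond from the α-hydroxy radical.
   - Fallback (known chemistry): set C16 by C–O bond formation instead. Oxidise 11 to the methyl ketone, methylenate (Wittig) and remove the acetonide. Carry out the hydroxyl-directed VO(acac)2/t-BuOOH epoxidation of the resulting isopropenyl carbinol, which is erythro-selective for 1,1-disubstituted allylic alcohols and gives the same 15R,16S relationship. Then open the epoxide CH2 with dilithioacetate (or with malonate followed by decarboxylation) and lactonise to 12.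
2. **Step 11 (proposed new step).**
   - Risks: allyl homodimerisation, E/Z erosion through π-allyl isomerisation, or reductive loss of the bromide/acetate pair.
   - Fallback (known chemistry): move the union to C12–C13 as a B-alkyl Suzuki–Miyaura coupling. One partner is the (E)-alkenyl iodide made from 7 by oxidation, Corey–Fuchs/MeI and hydrozirconation–iodination. The other is the 9-BBN adduct of the vinyl carbinol acetate made from 12 by primary-selective oxidation, Takai-type (Zn/CH2I2/TiCl4) methylenation and acetylation.
3. **Step 5.**
   - Risks: glycol cleavage by PhI(OAc)2, a fragile α-hydroxy aldehyde, and sensitivity of the furan to the oxidant.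
   - Fallback: buy C10 at the carboxyl oxidation level. Couple the redox-active ester of the L-malic acid acetonide [(S)-2,2-dimethyl-5-oxo-1,3-dioxolane-4-acetic acid] with (E)-3-(4-iodopent-3-enyl)furan by decarboxylative alkenylation, which makes the C8–C9 bond. Reduce the dioxolanone with DIBAL-H to the lactol and apply the same Wittig reaction to reach 8.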